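**Assumption (one line):** from the SMILES the target is the trans-(2R,3S) dihydrobenzofuran carrying an erythro-(1S,2R) arylglycerol β-aryl ether; by analogy with related aryldiazoacetate insertions the (S)-PTTL rhodium catalyst is taken to give the 2R ring (if the sense is opposite, use the (R)-catalyst).

## Retrosynthetic overview
1. Target ⇐ desilylation and acetal hydrolysis of a fully assembled, protected triol.
2. Side-chain stereodiad (C–OH and C–OAr) ⇐ ketoreductase dynamic kinetic reduction of an α-aryloxy-β-keto ester, made by aldol of an aryloxyacetate with silyl-protected vanillin, then oxidation.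
3. Dihydrobenzofuran ⇐ Rh(II)-catalysed enantioselective intramolecular C–H insertion of an aryldiazoacetate into a benzylic ether C–H (cis), then C3 epimerisation to trans.
4. Diazo precursor ⇐ 5-bromovanillin + syringyl benzyl bromide (Williamson), acetal protection, Pd/Reformatsky arylation, diazo transfer.
5. Rings: all three arenes are purchased; the only ring built is the dihydrofuran (step 8). The dioxolane is a temporary protecting ring (on in step 5, off in step 18).

## Route

**Step 1**
Reactants: 1 syringaldehyde; 2 tert-butyl bromoacetate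
Product: 3 tert-butyl 2-(4-formyl-2,6-dimethoxyphenoxy)acetate
Conditions: K2CO3, DMF, 60 °C
Reagents that add atoms: tert-butyl bromoacetate (2), CC(C)(C)OC(=O)CBr
Why: Williamson etherification (SN2) of the acidic, hindered phenoxide on an unhindered α-bromo ester; this installs the future C8/C9 unit and caps the syringyl OH.

**Step 2**
Reactants: 3
Product: 4 tert-butyl 2-[4-(hydroxymethyl)-2,6-dimethoxyphenoxy]acetate
Conditions: NaBH4, MeOH–THF, 0 °C
Reagents that add atoms: none
Why: Chemoselective borohydride reduction of the aldehyde; the tert-butyl ester is inert at 0 °C.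

**Step 3**
Reactants: 4
Product: 5 tert-butyl 2-[4-(bromomethyl)-2,6-dimethoxyphenoxy]acetate
Conditions: CBr4, PPh3, CH2Cl2, 0 °C
Reagents that add atoms: carbon tetrabromide, BrC(Br)(Br)Br
Why: Appel bromination of a primary benzylic alcohol under neutral conditions, so the acid-labile tert-butyl ester survives.

**Step 4**
Reactants: 5; 6 5-bromovanillin (3-bromo-4-hydroxy-5-methoxybenzaldehyde)
Product: 7 tert-butyl 2-{4-[(2-bromo-4-formyl-6-methoxyphenoxy)methyl]-2,6-dimethoxyphenoxy}acetate
Conditions: K2CO3, DMF, rt → 50 °C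
Reagents that add atoms: bromide 5, COc1cc(CBr)cc(OC)c1OCC(=O)OC(C)(C)C
Why: Williamson benzylation of the phenoxide; this O–CH2–Ar unit supplies the C–H that later becomes C2 of the dihydrobenzofuran.

**Step 5**
Reactants: 7
Product: 8 the 1,3-dioxolane of 7: tert-butyl 2-{4-[(2-bromo-4-(1,3-dioxolan-2-yl)-6-methoxyphenoxy)methyl]-2,6-dimethoxyphenoxy}acetate
Conditions: ethylene glycol, HC(OEt)3, PPTS (cat.), toluene, 50 °C
Reagents that add atoms: ethylene glycol, OCCO
Why: Acetalisation with orthoformate as water scavenger masks the aldehyde against the zinc enolate, carbenoid, hydride, LDA and enzyme steps; PPTS spares the tert-butyl ester and benzyl aryl ether.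

**Step 6**
Reactants: 8; 9 methyl bromoacetate (used as its Reformatsky reagent)
Product: 10 methyl 2-[2-({4-[2-(tert-butoxy)-2-oxoethoxy]-3,5-dimethoxyphenyl}methoxy)-5-(1,3-dioxolan-2-yl)-3-methoxyphenyl]acetate
Conditions: BrZnCH2CO2Me (from 9, Zn, THF), Pd(dba)2/Q-Phos (2–5 mol%), THF, rt → 50 °C
Reagents that add atoms: methyl bromoacetate (9), COC(=O)CBr, as COC(=O)C[Zn]Br
Why: Pd-catalysed Negishi-type coupling of a Reformatsky reagent with the aryl bromide gives the arylacetate under neutral conditions that tolerate the acetal and both esters.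

**Step 7**
Reactants: 10
Product: 11 methyl 2-diazo-2-[2-({4-[2-(tert-butoxy)-2-oxoethoxy]-3,5-dimethoxyphenyl}methoxy)-5-(1,3-dioxolan-2-yl)-3-methoxyphenyl]acetate
Conditions: p-ABSA, DBU, MeCN, 0 °C → rt
Reagents that add atoms: p-acetamidobenzenesulfonyl azide, CC(=O)Nc1ccc(cc1)S(=O)(=O)N=[N+]=[N-]
Why: Regitz diazo transfer occurs only at the arylacetate CH2; the aryloxyacetate CH2 is not acidic enough for DBU.

**Step 8**
Reactants: 11
Product: 12 methyl (2R,3S)-cis-2-{4-[2-(tert-butoxy)-2-oxoethoxy]-3,5-dimethoxyphenyl}-5-(1,3-dioxolan-2-yl)-7-methoxy-2,3-dihydro-1-benzofuran-3-carboxylate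
Conditions: Rh2(S-PTTL)4 (1–2 mol%), toluene, −78 → −40 °C
Reagents that add atoms: none
Why: Enantioselective intramolecular 1,5 C–H insertion of the donor/acceptor Rh carbenoid into the activated benzylic ether C–H closes the dihydrofuran ring cis-selectively, and the chiral Rh(II) carboxylate sets C2 as R (first stereocentres of the route).

**Step 9**
Reactants: 12
Product: 13 methyl (2R,3R)-trans-2-{4-[2-(tert-butoxy)-2-oxoethoxy]-3,5-dimethoxyphenyl}-5-(1,3-dioxolan-2-yl)-7-methoxy-2,3-dihydro-1-benzofuran-3-carboxylate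
Conditions: NaOMe (0.3 equiv), MeOH–THF, 0 °C → rt
Reagents that add atoms: none
Why: Enolate-mediated epimerisation at C3 gives the thermodynamically favoured trans ester; C2 is untouched because ring-opening would be a disfavoured retro-5-endo process, and the tert-butyl ester does not transesterify at rt.

**Step 10**
Reactants: 13
Product: 14 tert-butyl 2-{4-[(2R,3S)-5-(1,3-dioxolan-2-yl)-3-(hydroxymethyl)-7-methoxy-2,3-dihydro-1-benzofuran-2-yl]-2,6-dimethoxyphenoxy}acetate
Conditions: LiBH4, THF, 0 °C → rt (recrystallise to upgrade ee if needed)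
Reagents that add atoms: none
Why: LiBH4 reduces the methyl ester selectively over the tert-butyl ester; the C3 label changes R → S by CIP priority only, with no change in geometry.

**Step 11**
Reactants: 14
Product: 15 TBS ether of 14: tert-butyl 2-{4-[(2R,3S)-3-[(tert-butyldimethylsilyloxy)methyl]-5-(1,3-dioxolan-2-yl)-7-methoxy-2,3-dihydro-1-benzofuran-2-yl]-2,6-dimethoxyphenoxy}acetate
Conditions: TBSCl, imidazole, DMF, rt
Reagents that add atoms: tert-butyldimethylsilyl chloride, CC(C)(C)[Si](C)(C)Cl
Why: Standard silylation of the primary alcohol so that only the ester α-CH2 is deprotonated in the aldol step.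

**Step 12**
Reactants: 16 vanillin
Product: 17 3-methoxy-4-(triisopropylsilyloxy)benzaldehyde
Conditions: TIPSCl, imidazole, DMF, rt
Reagents that add atoms: triisopropylsilyl chloride, CC(C)[Si](Cl)(C(C)C)C(C)C
Why: Phenol silylation; the TIPS aryl ether survives LDA, Dess–Martin oxidation and neutral aqueous buffer and is later removed with fluoride.

**Step 13**
Reactants: 15; 17
Product: 18 tert-butyl 3-hydroxy-3-[3-methoxy-4-(triisopropylsilyloxy)phenyl]-2-(aryloxy)propanoate, where aryloxy is the 2,6-dimethoxy-4-[(2R,3S)-dihydrobenzofuran-2-yl]phenoxy group of 15 (diastereomer mixture at C2/C3 of the propanoate)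
Conditions: LDA, THF, −78 °C; then 17; AcOH quench at −78 °C
Reagents that add atoms: aldehyde 17, COc1cc(C=O)ccc1O[Si](C(C)C)(C(C)C)C(C)C
Why: Lithium-enolate aldol addition of an aryloxyacetate to a benzaldehyde forms the C7–C8 bond of the β-O-4 unit reliably even with a 2,6-dimethoxyaryl ether; the new stereocentres are not controlled here and are reset in steps 14–15.

**Step 14**
Reactants: 18
Product: 19 tert-butyl 3-[3-methoxy-4-(triisopropylsilyloxy)phenyl]-3-oxo-2-(aryloxy)propanoate (C2 configurationally labile)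
Conditions: Dess–Martin periodinane, NaHCO3, CH2Cl2, 0 °C → rt
Reagents that add atoms: none
Why: Buffered Dess–Martin oxidation of the benzylic alcohol gives the β-keto ester without harming the acetal, silyl ethers or electron-rich arenes; the acidic C2–H now makes C2 freely epimerisable.

**Step 15**
Reactants: 19
Product: 20 tert-butyl (2S,3S)-3-hydroxy-3-[3-methoxy-4-(triisopropylsilyloxy)phenyl]-2-(aryloxy)propanoate (anti)
Conditions: ketoreductase (NADPH-dependent KRED, anti/3S-selective variant chosen from a panel), NADP+ (cat.), glucose dehydrogenase/glucose, KPi buffer pH 7.0, 20% DMSO, 30 °C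
Reagents that add atoms: none
Why: Ketoreductase dynamic reductive kinetic resolution: C2 racemises by enolisation faster than reduction, and the enzyme reduces only the 2S epimer with hydride delivery to one carbonyl face, setting both side-chain centres (2S,3S, anti) under enzyme control independent of the remote ring stereocentres.

**Step 16**
Reactants: 20
Product: 21 (1S,2R)-2-(aryloxy)-1-[3-methoxy-4-(triisopropylsilyloxy)phenyl]propane-1,3-diol (aryloxy still carrying the TBS ether and dioxolane)
Conditions: LiAlH4, THF, 0 °C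
Reagents that add atoms: none
Why: Hydride reduction of the tert-butyl ester to the primary alcohol, assisted by the neighbouring alkoxide; no stereocentre is touched, and the C2 label changes S → R by CIP priority only.

**Step 17**
Reactants: 21
Product: 22 (1S,2R)-2-{4-[(2R,3S)-5-(1,3-dioxolan-2-yl)-3-(hydroxymethyl)-7-methoxy-2,3-dihydro-1-benzofuran-2-yl]-2,6-dimethoxyphenoxy}-1-(4-hydroxy-3-methoxyphenyl)propane-1,3-diol
Conditions: TBAF, AcOH, THF, 0 °C → rt
Reagents that add atoms: none
Why: Buffered fluoride cleaves both the aryl TIPS and alkyl TBS ethers while the acetal keeps the aldehyde masked.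

**Step 18**
Reactants: 22
Product: 23 target, (2R,3S)-2-(4-{[(1S,2R)-1,3-dihydroxy-1-(4-hydroxy-3-methoxyphenyl)propan-2-yl]oxy}-3,5-dimethoxyphenyl)-3-(hydroxymethyl)-7-methoxy-2,3-dihydro-1-benzofuran-5-carbaldehyde
Conditions: PPTS (cat.), acetone–H2O (9:1), rt → 40 °C
Reagents that add atoms: water, O
Why: Mild acid-catalysed acetal hydrolysis releases the electron-rich aryl aldehyde under conditions too weak to ionise the benzylic alcohol or open the dihydrobenzofuran.

## Compound list
1 | syringaldehyde | COc1cc(C=O)cc(OC)c1O | starting material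
2 | tert-butyl bromoacetate | CC(C)(C)OC(=O)CBr | starting material
3 | tert-butyl 2-(4-formyl-2,6-dimethoxyphenoxy)acetate | COc1cc(C=O)cc(OC)c1OCC(=O)OC(C)(C)C | intermediate
4 | tert-butyl 2-[4-(hydroxymethyl)-2,6-dimethoxyphenoxy]acetate | COc1cc(CO)cc(OC)c1OCC(=O)OC(C)(C)C | intermediate
5 | tert-butyl 2-[4-(bromomethyl)-2,6-dimethoxyphenoxy]acetate | COc1cc(CBr)cc(OC)c1OCC(=O)OC(C)(C)C | intermediate
6 | 5-bromovanillin | COc1cc(C=O)cc(Br)c1O | starting material
7 | benzyl aryl ether aldehyde | COc1cc(C=O)cc(Br)c1OCc1cc(OC)c(OCC(=O)OC(C)(C)C)c(OC)c1 | intermediate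
8 | dioxolane of 7 | COc1cc(C2OCCO2)cc(Br)c1OCc1cc(OC)c(OCC(=O)OC(C)(C)C)c(OC)c1 | intermediate
9 | methyl bromoacetate | COC(=O)CBr | starting material
10 | methyl arylacetate | COC(=O)Cc1cc(C2OCCO2)cc(OC)c1OCc1cc(OC)c(OCC(=O)OC(C)(C)C)c(OC)c1 | intermediate
11 | methyl aryldiazoacetate | COC(=O)C(=[N+]=[N-])c1cc(C2OCCO2)cc(OC)c1OCc1cc(OC)c(OCC(=O)OC(C)(C)C)c(OC)c1 | intermediate
12 | cis-(2R,3S) dihydrobenzofuran methyl ester | CC(C)(C)OC(=O)COc1c(OC)cc([C@@H]2Oc3c(OC)cc(C4OCCO4)cc3[C@@H]2C(=O)OC)cc1OC | intermediate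
13 | trans-(2R,3R) dihydrobenzofuran methyl ester | CC(C)(C)OC(=O)COc1c(OC)cc([C@@H]2Oc3c(OC)cc(C4OCCO4)cc3[C@H]2C(=O)OC)cc1OC | intermediate
14 | trans-(2R,3S) 3-hydroxymethyl dihydrobenzofuran | CC(C)(C)OC(=O)COc1c(OC)cc([C@@H]2Oc3c(OC)cc(C4OCCO4)cc3[C@H]2CO)cc1OC | intermediate
15 | TBS ether of 14 | CC(C)(C)OC(=O)COc1c(OC)cc([C@@H]2Oc3c(OC)cc(C4OCCO4)cc3[C@H]2CO[Si](C)(C)C(C)(C)C)cc1OC | intermediate
16 | vanillin | COc1cc(C=O)ccc1O | starting material
17 | 3-methoxy-4-(triisopropylsilyloxy)benzaldehyde | COc1cc(C=O)ccc1O[Si](C(C)C)(C(C)C)C(C)C | intermediate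
18 | aldol adduct (mixture at side-chain C2/C3) | COc1cc(C(O)C(C(=O)OC(C)(C)C)Oc2c(OC)cc([C@@H]3Oc4c(OC)cc(C5OCCO5)cc4[C@H]3CO[Si](C)(C)C(C)(C)C)cc2OC)ccc1O[Si](C(C)C)(C(C)C)C(C)C | intermediate
19 | α-aryloxy-β-keto ester (C2 labile) | COc1cc(C(=O)C(C(=O)OC(C)(C)C)Oc2c(OC)cc([C@@H]3Oc4c(OC)cc(C5OCCO5)cc4[C@H]3CO[Si](C)(C)C(C)(C)C)cc2OC)ccc1O[Si](C(C)C)(C(C)C)C(C)C | intermediate
20 | (2S,3S)-anti β-hydroxy ester | COc1cc([C@H](O)[C@@H](C(=O)OC(C)(C)C)Oc2c(OC)cc([C@@H]3Oc4c(OC)cc(C5OCCO5)cc4[C@H]3CO[Si](C)(C)C(C)(C)C)cc2OC)ccc1O[Si](C(C)C)(C(C)C)C(C)C | intermediate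
21 | (1S,2R)-1,3-diol, silyl ethers and acetal intact | COc1cc([C@H](O)[C@@H](CO)Oc2c(OC)cc([C@@H]3Oc4c(OC)cc(C5OCCO5)cc4[C@H]3CO[Si](C)(C)C(C)(C)C)cc2OC)ccc1O[Si](C(C)C)(C(C)C)C(C)C | intermediate
22 | desilylated acetal | COc1cc([C@H](O)[C@@H](CO)Oc2c(OC)cc([C@@H]3Oc4c(OC)cc(C5OCCO5)cc4[C@H]3CO)cc2OC)ccc1O | intermediate
23 | CID53356209 | COc1cc([C@H](O)[C@@H](CO)Oc2c(OC)cc([C@@H]3Oc4c(OC)cc(C=O)cc4[C@H]3CO)cc2OC)ccc1O | target

## Summary
Total steps: 18.
Longest linear sequence: 17 steps (steps 1–11 and 13–18, from syringaldehyde); step 12 is a one-step side branch.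

Three steps most likely to fail, each with a fallback that changes the approach:

1. **Step 15 (ketoreductase reduction).** Substrate 19 is large and lipophilic, and a variant giving the anti-(2S,3S) product has to be found by screening. Fallback: move the enzymatic reduction to a small substrate by reordering the assembly. Run aldol, oxidation and ketoreductase reduction on the acetal of 3 before the benzofuran exists, then convert the benzylic position to the bromide and build the dihydrobenzofuran last (steps 4–10).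

2. **Step 8 (Rh C–H insertion).** Enantioselectivity and cis selectivity may be lower on this more heavily oxygenated substrate. Fallback: build the ring from an acyclic precursor instead. Use Ru–TsDPEN transfer hydrogenation with dynamic kinetic resolution of an α-(2-alkoxyaryl)-β-keto ester to set the C3 centre, then acid-promoted cyclodehydration through the syringyl benzylic cation to the thermodynamic trans-dihydrobenzofuran.

3. **Step 6 (Pd/Reformatsky arylation).** The ortho-alkoxy aryl bromide may couple sluggishly. Fallback: install the two-carbon unit by sigmatropic chemistry. O-allylate vanillin, run a Claisen rearrangement to 5-allylvanillin, alkylate with 5, then cleave the alkene (OsO4/NaIO4) and oxidise/esterify to the arylacetate, carrying the aldehyde as a silyl-protected benzylic alcohol through the oxidation.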